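**Plan**

1. Retrosynthesis (ring atoms O1, C2–C6; side-chain carbons C1′–C12′ counted from the acyl carbon): cut first the C3–C1′ bond (C-acylation of the ring dione by the side-chain acid), then the ring bond O1–C6, then the C6′=C7′ alkene (Julia–Kocienski) and the C8′–C9′ bond (aldol).
2. Enabling feature: in the dihydropyranone ring, O1 sits on C6, a secondary carbon that carries a methyl group and lies three carbons (C5, C4, C3) from the carboxyl carbon C2. The unit O1–C6(H)–CH3 is therefore the Markovnikov hydro-acyloxylation pattern of a terminal alkene C6=CH2, and the carbonyl oxygen of a tert-butyl ester at C2 can close the six-membered ring onto C6, the tert-butyl group leaving in the same event.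
3. Forward order: β-keto ester, then ring closure (steps 1–2); citronellol to the sulfone (3–6); aldol and dioxane aldehyde (7–12); olefination and oxidation to the acid (13–15); C-acylation of the ring and deprotection (16–17).
4. Stereochemistry: ring C6 from the chiral cobalt salen catalyst; C4′ from (R)-citronellol; C10′ from (S)-2-methylbutan-1-ol; C8′ and C9′ from an Evans syn-aldol with the (S)-4-benzyloxazolidinone; the E-alkene from the Julia–Kocienski olefination.

Key step: step 2

Assumption: one enantiomer of the cobalt salen complex is taken to give the 6R lactone in step 2; the sense of induction is to be established on the first run.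
Remark: 3-[(4-methoxybenzyl)oxy]propanoic acid is taken as a catalogue compound; the ring dione is written as its diketo tautomer and the 3-acyl compounds as their 4-hydroxy enol tautomers.

**Route**

Step 1
Reactants: 1 but-3-enoic acid; 2 Meldrum's acid (2,2-dimethyl-1,3-dioxane-4,6-dione)
Product: 4 tert-butyl 3-oxohex-5-enoate, via acyl Meldrum's acid 3 (not isolated)
Conditions: DCC, DMAP, CH2Cl2, −10 °C → rt; urea filtered off, DMAP washed out (aq. KHSO4); then t-BuOH, PhMe, 90 °C
Reagents that add atoms: tert-butanol, CC(C)(C)O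
Why: C-acylation of Meldrum's acid by the DCC-activated acid and thermal cycloreversion of the acyl Meldrum's acid to an acylketene that tert-butanol traps (acyl Meldrum's acid route to β-keto esters) should give 4; the acylated Meldrum's acid is enolised toward the ring, which should keep the β,γ-alkene from moving into conjugation.

Step 2
Reactants: 4 tert-butyl 3-oxohex-5-enoate
Product: 5 (6R)-6-methyloxane-2,4-dione [(R)-6-methyldihydro-2H-pyran-2,4(3H)-dione]
Conditions: [trans-N,N′-bis(3,5-di-tert-butylsalicylidene)cyclohexane-1,2-diaminato]cobalt, C36H52CoN2O2 (divalent cobalt, 5 mol %, whichever enantiomer gives the 6R lactone), 1-fluoro-2,4,6-trimethylpyridinium tetrafluoroborate (1.2 equiv), PhSiH3 (1.2 equiv), PhCF3, 0 °C, argon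
Reagents that add atoms: none
Why: Proposed new method: the salen complex of divalent cobalt is oxidised by the N-fluoropyridinium salt and turned by PhSiH3 into a trivalent cobalt hydride, which transfers a hydrogen atom to the terminal CH2 of the alkene (Markovnikov, since only this gives a secondary radical); the radical is captured by cobalt and oxidised to a tetravalent alkylcobalt species, whose carbon is attacked by the carbonyl oxygen of the tert-butyl ester to give a cyclic dialkoxycarbenium ion that sheds 2-methylpropene. The closest known reaction type is the cobalt salen hydrogen-atom-transfer/radical-polar-crossover hydroalkoxylation and hydroacyloxylation of unactivated alkenes, known to give lactones from alkenyl esters with loss of the ester alkyl group and, with chiral salen ligands, enantioenriched 2-methyl cyclic ethers; new here are the enantioselective six-membered lactone closure and the β-keto ester substrate. The dihydropyranone ring closes in the 6-exo mode: O1 bonds to the internal alkene carbon (C6) and the former CH2 stays outside the ring as the 6-methyl group. The C6 stereocentre is set by the chiral salen ligand, because the C–O bond forms by displacement at the cobalt-bound carbon of interconverting diastereomeric alkylcobalt intermediates. The step needs cyclisation to outrun cobalt-hydride migration of the allyl ketone alkene into conjugation, alkene reduction and fluorination of the C3 methylene; the monosubstituted alkene (a fast hydrogen-atom acceptor), the ester carbonyl placed for a six-membered transition state, the easily lost tert-butyl group and neutral conditions at 0 °C, in which the β-keto ester stays largely in the keto form, should secure this.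

Step 3
Reactants: 6 (R)-citronellol [(3R)-3,7-dimethyloct-6-en-1-ol]; 7 1-phenyl-1H-tetrazole-5-thiol
Product: 8 5-{[(3R)-3,7-dimethyloct-6-en-1-yl]sulfanyl}-1-phenyl-1H-tetrazole
Conditions: PPh3, DIAD, THF, 0 °C → rt
Reagents that add atoms: none
Why: Mitsunobu reaction of a primary alcohol with the acidic tetrazole thiol should give the thioether cleanly; the C3 stereocentre is not involved.

Step 4
Reactants: 8 5-{[(3R)-3,7-dimethyloct-6-en-1-yl]sulfanyl}-1-phenyl-1H-tetrazole
Product: 9 5-{[(3R)-3,7-dimethyloct-6-en-1-yl]sulfonyl}-1-phenyl-1H-tetrazole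
Conditions: (NH4)6Mo7O24·4H2O (10 mol %), 30% aq. H2O2, EtOH, 0 °C → rt
Reagents that add atoms: hydrogen peroxide, OO
Why: Molybdate-catalysed peroxide oxidation of sulfide to sulfone is the standard entry to Julia–Kocienski sulfones and, at or below room temperature, should leave the isolated trisubstituted alkene untouched.

Step 5
Reactants: 9 5-{[(3R)-3,7-dimethyloct-6-en-1-yl]sulfonyl}-1-phenyl-1H-tetrazole
Product: 12 (4R)-4-methyl-6-[(1-phenyl-1H-tetrazol-5-yl)sulfonyl]hexan-1-ol, via ozonide 10 (not isolated), via aldehyde 11 (not isolated)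
Conditions: O3, CH2Cl2, −78 °C; then NaBH4 (excess), MeOH, −78 → 0 °C
Reagents that add atoms: ozone, [O-][O+]=O
Why: Ozonolysis of the only alkene with reductive (borohydride) work-up should deliver the primary alcohol at what becomes C1′ of the chain; the sulfone is inert to ozone and to NaBH4 at 0 °C.

Step 6
Reactants: 12 (4R)-4-methyl-6-[(1-phenyl-1H-tetrazol-5-yl)sulfonyl]hexan-1-ol
Product: 13 5-{[(3R)-6-{[tert-butyl(dimethyl)silyl]oxy}-3-methylhexyl]sulfonyl}-1-phenyl-1H-tetrazole
Conditions: TBSCl, imidazole, CH2Cl2, rt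
Reagents that add atoms: tert-butyldimethylsilyl chloride, CC(C)(C)[Si](C)(C)Cl
Why: Imidazole-promoted silylation of the primary alcohol masks it for the strongly basic olefination.

Step 7
Reactants: 14 (S)-2-methylbutan-1-ol
Product: 15 (S)-2-methylbutanal
Conditions: TEMPO (1 mol %), KBr, NaOCl, NaHCO3, CH2Cl2/H2O, 0 °C; dried CH2Cl2 solution used at once
Reagents that add atoms: none
Why: Nitroxyl-catalysed hypochlorite oxidation of a primary alcohol stops at the aldehyde and, run cold and buffered, should not racemise the α-stereocentre; the volatile aldehyde is used in solution.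

Step 8
Reactants: 16 (S)-4-benzyloxazolidin-2-one; 17 3-[(4-methoxybenzyl)oxy]propanoic acid
Product: 19 (4S)-4-benzyl-3-{3-[(4-methoxybenzyl)oxy]propanoyl}oxazolidin-2-one, via mixed pivalic anhydride 18 (not isolated)
Conditions: t-BuCOCl, Et3N, THF, −20 °C; then 16, LiCl, −20 °C → rt
Reagents that add atoms: none
Why: N-acylation of the oxazolidinone through the mixed pivalic anhydride (LiCl-assisted) is the usual one-pot preparation of Evans imides.

Step 9
Reactants: 19 (4S)-4-benzyl-3-{3-[(4-methoxybenzyl)oxy]propanoyl}oxazolidin-2-one; 15 (S)-2-methylbutanal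
Product: 22 (4S)-4-benzyl-3-[(2S,3R,4S)-3-hydroxy-2-{[(4-methoxybenzyl)oxy]methyl}-4-methylhexanoyl]oxazolidin-2-one, via boron enolate 20 (not isolated), via boron aldolate 21 (not isolated)
Conditions: Bu2BOTf, Et3N, CH2Cl2, −78 → 0 °C; then 15, −78 → 0 °C; then pH 7 buffer, MeOH, 30% H2O2, 0 °C
Reagents that add atoms: none
Why: Evans syn-aldol reaction: the Z-boron enolate reacts through a chair Zimmerman–Traxler transition state in which the (S)-benzyl auxiliary dictates the enolate face, setting C2 (S) and C3 (R) of the hexanoyl chain (C8′ and C9′ of the target) with reagent control that should override the weak bias of the α-methyl aldehyde.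

Step 10
Reactants: 22 (4S)-4-benzyl-3-[(2S,3R,4S)-3-hydroxy-2-{[(4-methoxybenzyl)oxy]methyl}-4-methylhexanoyl]oxazolidin-2-one
Product: 23 (4S)-4-benzyl-3-{(2S,4R,5S)-4-[(2S)-butan-2-yl]-2-(4-methoxyphenyl)-1,3-dioxane-5-carbonyl}oxazolidin-2-one
Conditions: DDQ (1.1 equiv), 4 Å molecular sieves, CH2Cl2, 0 °C
Reagents that add atoms: none
Why: DDQ oxidation of the p-methoxybenzyl ether to a benzylic oxocarbenium ion under anhydrous conditions and capture by the β-hydroxyl (oxidative acetalisation) should give the 1,3-dioxane, the acetal centre settling with the aryl group equatorial, cis to the equatorial sec-butyl group.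

Step 11
Reactants: 23 (4S)-4-benzyl-3-{(2S,4R,5S)-4-[(2S)-butan-2-yl]-2-(4-methoxyphenyl)-1,3-dioxane-5-carbonyl}oxazolidin-2-one
Product: 24 {(2S,4R,5S)-4-[(2S)-butan-2-yl]-2-(4-methoxyphenyl)-1,3-dioxan-5-yl}methanol
Conditions: LiBH4, MeOH (1 equiv), THF, 0 °C
Reagents that add atoms: none
Why: Reductive cleavage of the N-acyloxazolidinone by LiBH4 gives the primary alcohol and returns the auxiliary; the acetal is inert.

Step 12
Reactants: 24 {(2S,4R,5S)-4-[(2S)-butan-2-yl]-2-(4-methoxyphenyl)-1,3-dioxan-5-yl}methanol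
Product: 25 (2S,4R,5S)-4-[(2S)-butan-2-yl]-2-(4-methoxyphenyl)-1,3-dioxane-5-carbaldehyde
Conditions: Dess–Martin periodinane, NaHCO3, CH2Cl2, 0 °C → rt
Reagents that add atoms: none
Why: Buffered Dess–Martin oxidation gives the aldehyde without acid; its α-centre is the equatorial, thermodynamically preferred epimer on the all-equatorial dioxane, so epimerisation is not expected.

Step 13
Reactants: 13 5-{[(3R)-6-{[tert-butyl(dimethyl)silyl]oxy}-3-methylhexyl]sulfonyl}-1-phenyl-1H-tetrazole; 25 (2S,4R,5S)-4-[(2S)-butan-2-yl]-2-(4-methoxyphenyl)-1,3-dioxane-5-carbaldehyde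
Product: 26 tert-butyl({(4R,6E)-7-[(2S,4R,5S)-4-[(2S)-butan-2-yl]-2-(4-methoxyphenyl)-1,3-dioxan-5-yl]-4-methylhept-6-en-1-yl}oxy)dimethylsilane
Conditions: 13, KN(SiMe3)2, DME, −60 °C; then 25, −60 °C → rt
Reagents that add atoms: none
Why: Julia–Kocienski olefination: addition of the potassium sulfonyl carbanion to the α-branched aldehyde, Smiles rearrangement and anti-elimination of SO2 and the tetrazolone anion should give the E-alkene, favoured by the phenyltetrazolyl sulfone, the potassium counter-ion and DME.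

Step 14
Reactants: 26 tert-butyl({(4R,6E)-7-[(2S,4R,5S)-4-[(2S)-butan-2-yl]-2-(4-methoxyphenyl)-1,3-dioxan-5-yl]-4-methylhept-6-en-1-yl}oxy)dimethylsilane
Product: 27 (4R,6E)-7-[(2S,4R,5S)-4-[(2S)-butan-2-yl]-2-(4-methoxyphenyl)-1,3-dioxan-5-yl]-4-methylhept-6-en-1-ol
Conditions: Bu4NF, THF, 0 °C → rt
Reagents that add atoms: none
Why: Fluoride-mediated desilylation; acetal and alkene are inert.

Step 15
Reactants: 27 (4R,6E)-7-[(2S,4R,5S)-4-[(2S)-butan-2-yl]-2-(4-methoxyphenyl)-1,3-dioxan-5-yl]-4-methylhept-6-en-1-ol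
Product: 29 (4R,6E)-7-[(2S,4R,5S)-4-[(2S)-butan-2-yl]-2-(4-methoxyphenyl)-1,3-dioxan-5-yl]-4-methylhept-6-enoic acid, via aldehyde 28 (not isolated)
Conditions: TEMPO (20 mol %), PhI(OAc)2 (2.2 equiv), MeCN/aq. NaH2PO4–Na2HPO4 buffer (pH 7), rt
Reagents that add atoms: water, O
Why: Nitroxyl-catalysed oxidation with PhI(OAc)2 in buffered aqueous acetonitrile takes the primary alcohol through the aldehyde hydrate to the acid without touching the alkene, and the buffer should keep the acetal intact.

Step 16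
Reactants: 29 (4R,6E)-7-[(2S,4R,5S)-4-[(2S)-butan-2-yl]-2-(4-methoxyphenyl)-1,3-dioxan-5-yl]-4-methylhept-6-enoic acid; 5 (6R)-6-methyloxane-2,4-dione
Product: 31 (6R)-3-{(4R,6E)-7-[(2S,4R,5S)-4-[(2S)-butan-2-yl]-2-(4-methoxyphenyl)-1,3-dioxan-5-yl]-4-methylhept-6-enoyl}-4-hydroxy-6-methyl-5,6-dihydro-2H-pyran-2-one, via enol ester 30 (not isolated)
Conditions: DCC, DMAP, CH2Cl2, 0 °C → rt
Reagents that add atoms: none
Why: DCC/DMAP esterification of the vinylogous acid at O4 followed by DMAP-mediated O-to-C acyl migration (Fries-type rearrangement) should give the hydrogen-bonded 3-acyl enol, the thermodynamic product, as known for 4-hydroxy-5,6-dihydropyran-2-ones; C6 is not involved.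

Step 17
Reactants: 31 (6R)-3-{(4R,6E)-7-[(2S,4R,5S)-4-[(2S)-butan-2-yl]-2-(4-methoxyphenyl)-1,3-dioxan-5-yl]-4-methylhept-6-enoyl}-4-hydroxy-6-methyl-5,6-dihydro-2H-pyran-2-one
Product: 32 (6R)-4-hydroxy-3-[(4R,6E,8S,9R,10S)-9-hydroxy-8-(hydroxymethyl)-4,10-dimethyldodec-6-enoyl]-6-methyl-5,6-dihydro-2H-pyran-2-one (target)
Conditions: AcOH/THF/H2O (3:1:1), 40 °C
Reagents that add atoms: none
Why: Acid-catalysed hydrolysis of the p-methoxybenzylidene acetal frees the 1,3-diol; the acyl pyranone, itself a vinylogous acid, and the alkene should tolerate aqueous acetic acid.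

**Compound list**

1 | but-3-enoic acid | C=CCC(=O)O | starting material
2 | Meldrum's acid (2,2-dimethyl-1,3-dioxane-4,6-dione) | CC1(C)OC(=O)CC(=O)O1 | starting material
3 | 5-(1-hydroxybut-3-en-1-ylidene)-2,2-dimethyl-1,3-dioxane-4,6-dione | C=CCC(O)=C1C(=O)OC(C)(C)OC1=O | intermediate, not isolated
4 | tert-butyl 3-oxohex-5-enoate | C=CCC(=O)CC(=O)OC(C)(C)C | intermediate
5 | (6R)-6-methyloxane-2,4-dione | C[C@@H]1CC(=O)CC(=O)O1 | intermediate
6 | (R)-citronellol, (3R)-3,7-dimethyloct-6-en-1-ol | OCC[C@H](C)CCC=C(C)C | starting material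
7 | 1-phenyl-1H-tetrazole-5-thiol | Sc1nnnn1-c1ccccc1 | starting material
8 | 5-{[(3R)-3,7-dimethyloct-6-en-1-yl]sulfanyl}-1-phenyl-1H-tetrazole | c1ccccc1-n1nnnc1SCC[C@H](C)CCC=C(C)C | intermediate
9 | 5-{[(3R)-3,7-dimethyloct-6-en-1-yl]sulfonyl}-1-phenyl-1H-tetrazole | c1ccccc1-n1nnnc1S(=O)(=O)CC[C@H](C)CCC=C(C)C | intermediate
10 | 5-{[(3R)-5-(5,5-dimethyl-1,2,4-trioxolan-3-yl)-3-methylpentyl]sulfonyl}-1-phenyl-1H-tetrazole (ozonide, mixture at the trioxolane carbon) | c1ccccc1-n1nnnc1S(=O)(=O)CC[C@H](C)CCC1OOC(C)(C)O1 | intermediate, not isolated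
11 | (4R)-4-methyl-6-[(1-phenyl-1H-tetrazol-5-yl)sulfonyl]hexanal | c1ccccc1-n1nnnc1S(=O)(=O)CC[C@H](C)CCC=O | intermediate, not isolated
12 | (4R)-4-methyl-6-[(1-phenyl-1H-tetrazol-5-yl)sulfonyl]hexan-1-ol | c1ccccc1-n1nnnc1S(=O)(=O)CC[C@H](C)CCCO | intermediate
13 | 5-{[(3R)-6-{[tert-butyl(dimethyl)silyl]oxy}-3-methylhexyl]sulfonyl}-1-phenyl-1H-tetrazole | c1ccccc1-n1nnnc1S(=O)(=O)CC[C@H](C)CCCO[Si](C)(C)C(C)(C)C | intermediate
14 | (S)-2-methylbutan-1-ol | CC[C@H](C)CO | starting material
15 | (S)-2-methylbutanal | CC[C@H](C)C=O | intermediate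
16 | (S)-4-benzyloxazolidin-2-one | O=C1N[C@@H](Cc2ccccc2)CO1 | starting material
17 | 3-[(4-methoxybenzyl)oxy]propanoic acid | COc1ccc(COCCC(=O)O)cc1 | starting material
18 | 3-[(4-methoxybenzyl)oxy]propanoic pivalic anhydride | COc1ccc(COCCC(=O)OC(=O)C(C)(C)C)cc1 | intermediate, not isolated
19 | (4S)-4-benzyl-3-{3-[(4-methoxybenzyl)oxy]propanoyl}oxazolidin-2-one | COc1ccc(COCCC(=O)N2[C@@H](Cc3ccccc3)COC2=O)cc1 | intermediate
20 | (Z)-dibutylboron enolate of 19 | CCCCB(CCCC)O/C(=C\COCc1ccc(OC)cc1)N1[C@@H](Cc2ccccc2)COC1=O | intermediate, not isolated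
21 | O-dibutylboryl aldolate of 22 | CC[C@H](C)[C@@H](OB(CCCC)CCCC)[C@@H](C(=O)N1[C@@H](Cc2ccccc2)COC1=O)COCc1ccc(OC)cc1 | intermediate, not isolated
22 | (4S)-4-benzyl-3-[(2S,3R,4S)-3-hydroxy-2-{[(4-methoxybenzyl)oxy]methyl}-4-methylhexanoyl]oxazolidin-2-one | CC[C@H](C)[C@@H](O)[C@@H](C(=O)N1[C@@H](Cc2ccccc2)COC1=O)COCc1ccc(OC)cc1 | intermediate
23 | (4S)-4-benzyl-3-{(2S,4R,5S)-4-[(2S)-butan-2-yl]-2-(4-methoxyphenyl)-1,3-dioxane-5-carbonyl}oxazolidin-2-one | CC[C@H](C)[C@H]1O[C@@H](c2ccc(OC)cc2)OC[C@@H]1C(=O)N1[C@@H](Cc2ccccc2)COC1=O | intermediate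
24 | {(2S,4R,5S)-4-[(2S)-butan-2-yl]-2-(4-methoxyphenyl)-1,3-dioxan-5-yl}methanol | CC[C@H](C)[C@H]1O[C@@H](c2ccc(OC)cc2)OC[C@@H]1CO | intermediate
25 | (2S,4R,5S)-4-[(2S)-butan-2-yl]-2-(4-methoxyphenyl)-1,3-dioxane-5-carbaldehyde | CC[C@H](C)[C@H]1O[C@@H](c2ccc(OC)cc2)OC[C@@H]1C=O | intermediate
26 | tert-butyl({(4R,6E)-7-[(2S,4R,5S)-4-[(2S)-butan-2-yl]-2-(4-methoxyphenyl)-1,3-dioxan-5-yl]-4-methylhept-6-en-1-yl}oxy)dimethylsilane | CC[C@H](C)[C@H]1O[C@@H](c2ccc(OC)cc2)OC[C@@H]1/C=C/C[C@H](C)CCCO[Si](C)(C)C(C)(C)C | intermediate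
27 | (4R,6E)-7-[(2S,4R,5S)-4-[(2S)-butan-2-yl]-2-(4-methoxyphenyl)-1,3-dioxan-5-yl]-4-methylhept-6-en-1-ol | CC[C@H](C)[C@H]1O[C@@H](c2ccc(OC)cc2)OC[C@@H]1/C=C/C[C@H](C)CCCO | intermediate
28 | (4R,6E)-7-[(2S,4R,5S)-4-[(2S)-butan-2-yl]-2-(4-methoxyphenyl)-1,3-dioxan-5-yl]-4-methylhept-6-enal | CC[C@H](C)[C@H]1O[C@@H](c2ccc(OC)cc2)OC[C@@H]1/C=C/C[C@H](C)CCC=O | intermediate, not isolated
29 | (4R,6E)-7-[(2S,4R,5S)-4-[(2S)-butan-2-yl]-2-(4-methoxyphenyl)-1,3-dioxan-5-yl]-4-methylhept-6-enoic acid | CC[C@H](C)[C@H]1O[C@@H](c2ccc(OC)cc2)OC[C@@H]1/C=C/C[C@H](C)CCC(=O)O | intermediate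
30 | (6R)-6-methyl-2-oxo-5,6-dihydro-2H-pyran-4-yl ester of acid 29 (enol ester) | CC[C@H](C)[C@H]1O[C@@H](c2ccc(OC)cc2)OC[C@@H]1/C=C/C[C@H](C)CCC(=O)OC3=CC(=O)O[C@H](C)C3 | intermediate, not isolated
31 | (6R)-3-{(4R,6E)-7-[(2S,4R,5S)-4-[(2S)-butan-2-yl]-2-(4-methoxyphenyl)-1,3-dioxan-5-yl]-4-methylhept-6-enoyl}-4-hydroxy-6-methyl-5,6-dihydro-2H-pyran-2-one | CC[C@H](C)[C@H]1O[C@@H](c2ccc(OC)cc2)OC[C@@H]1/C=C/C[C@H](C)CCC(=O)C3=C(O)C[C@@H](C)OC3=O | intermediate
32 | (6R)-4-hydroxy-3-[(4R,6E,8S,9R,10S)-9-hydroxy-8-(hydroxymethyl)-4,10-dimethyldodec-6-enoyl]-6-methyl-5,6-dihydro-2H-pyran-2-one | CC[C@H](C)[C@@H](O)[C@@H](/C=C/C[C@H](C)CCC(=O)C1=C(O)C[C@@H](C)OC1=O)CO | target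

**Count**

Total steps: 17. Longest linear sequence: 10 steps (steps 8–17, or equally step 7 followed by steps 9–17).

**Steps most likely to fail, with fallbacks**

Step 2 (Proposed new method). The cobalt hydride may move the alkene into conjugation with the ketone instead of allowing ring closure, the alkene may simply be reduced, the active methylene may be fluorinated by the oxidant, and enantio-induction may be low on a chain that has no gem-disubstitution to fix its conformation. The fallback uses known chemistry and closes the ring at the acyl carbon instead. It sets out from Meldrum's acid 2, which is C-acylated with diketene (Et3N, CH2Cl2) to 5-(1-hydroxy-3-oxobutylidene)-2,2-dimethyl-1,3-dioxane-4,6-dione F1. Heating with tert-butanol in toluene gives tert-butyl 3,5-dioxohexanoate F2. An (R)-selective NADPH-dependent ketoreductase (alcohol dehydrogenase, propan-2-ol for cofactor recycling) reduces only the C5 ketone to tert-butyl (5R)-5-hydroxy-3-oxohexanoate F3. CF3CO2H in CH2Cl2 then lactonises with loss of the tert-butyl group, and the route is rejoined at 5.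

Step 1. The β,γ double bond may migrate into conjugation with the carbonyl group under DMAP or during the thermolysis, giving the crotonyl isomer that cannot serve in step 2. The fallback avoids base altogether and sets out from acid 1: (COCl)2 with catalytic DMF gives but-3-enoyl chloride F4, which is treated in CH2Cl2 at 0 °C with 1-tert-butoxy-1-(trimethylsilyloxy)ethene F5 (made from tert-butyl acetate, LiN(iPr)2 and Me3SiCl). This Claisen-type C-acylation of the ketene silyl acetal rejoins the route at 4.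

Step 16. Acylation may stop at the enol ester, the O-to-C acyl migration may be slow against N-acylurea formation, and the valuable acid may be lost in a late convergent step. The fallback is a Lacey–Dieckmann construction that builds the ring around the acyl group. It sets out from acid 29 and Meldrum's acid 2 (DCC, DMAP, CH2Cl2), which give 5-{(4R,6E)-7-[(2S,4R,5S)-4-[(2S)-butan-2-yl]-2-(4-methoxyphenyl)-1,3-dioxan-5-yl]-1-hydroxy-4-methylhept-6-en-1-ylidene}-2,2-dimethyl-1,3-dioxane-4,6-dione F6. Thermolysis in toluene in the presence of commercial methyl (R)-3-hydroxybutanoate traps the acylketene as (2R)-4-methoxy-4-oxobutan-2-yl (6R,8E)-9-[(2S,4R,5S)-4-[(2S)-butan-2-yl]-2-(4-methoxyphenyl)-1,3-dioxan-5-yl]-6-methyl-3-oxonon-8-enoate F7. Bu4NF in THF then effects Dieckmann cyclisation of the β-keto ester carbon onto the methyl ester, rejoining the route at 31.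

**Further compounds**

F1 | step 2 | 5-(1-hydroxy-3-oxobutylidene)-2,2-dimethyl-1,3-dioxane-4,6-dione | CC(=O)CC(O)=C1C(=O)OC(C)(C)OC1=O
F2 | step 2 | tert-butyl 3,5-dioxohexanoate | CC(=O)CC(=O)CC(=O)OC(C)(C)C
F3 | step 2 | tert-butyl (5R)-5-hydroxy-3-oxohexanoate | C[C@@H](O)CC(=O)CC(=O)OC(C)(C)C
F4 | step 1 | but-3-enoyl chloride | C=CCC(=O)Cl
F5 | step 1 | 1-tert-butoxy-1-(trimethylsilyloxy)ethene | C=C(OC(C)(C)C)O[Si](C)(C)C
F6 | step 16 | 5-{(4R,6E)-7-[(2S,4R,5S)-4-[(2S)-butan-2-yl]-2-(4-methoxyphenyl)-1,3-dioxan-5-yl]-1-hydroxy-4-methylhept-6-en-1-ylidene}-2,2-dimethyl-1,3-dioxane-4,6-dione | CC[C@H](C)[C@H]1O[C@@H](c2ccc(OC)cc2)OC[C@@H]1/C=C/C[C@H](C)CCC(O)=C3C(=O)OC(C)(C)OC3=O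
F7 | step 16 | (2R)-4-methoxy-4-oxobutan-2-yl (6R,8E)-9-[(2S,4R,5S)-4-[(2S)-butan-2-yl]-2-(4-methoxyphenyl)-1,3-dioxan-5-yl]-6-methyl-3-oxonon-8-enoate | CC[C@H](C)[C@H]1O[C@@H](c2ccc(OC)cc2)OC[C@@H]1/C=C/C[C@H](C)CCC(=O)CC(=O)O[C@H](C)CC(=O)OC
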